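## Analysis of the target

Compound 27 is a cyclopent-2-en-1-one, numbered here C1 (carbonyl), C2 (enol ether carbon with OMe), C3 (alkene carbon with a 4-hydroxyphenyl group), C4 and C5. C4 is also the spiro carbon of an oxirane (C4–O–C6H2), and C5 carries a methoxy group and the second 4-hydroxyphenyl ring. The only stereocentres are C4 and C5: adjacent, fully substituted, both R, with the oxirane oxygen on C4 and the methoxy oxygen on C5 on opposite faces of the five-membered ring (C6 cis to the C5 methoxy, the C5 aryl cis to the oxirane oxygen). Neither centre bears hydrogen, so nothing can be corrected by epimerisation; the configuration must be set once, absolutely, and then left alone. Several sites are sensitive. The oxirane is allylic to the enol ether and acid-labile. A free alkoxide on C4 is β to the C1 ketone through C5 and could cleave C4–C5 by retro-aldol reaction. The tertiary benzylic ether at C5 is para to a phenol and can ionise through a quinone methide. The phenols need masking through oxidation and ozonolysis. The difficulty is two contiguous oxygenated quaternary stereocentres in a crowded cyclopentenone that is labile to acid and base. The strategy rests on the fragment C6–C4(O)–C5(OMe)(Ar): a C4 oxygen anti to a C5 methoxy group, next to a C6 oxygen, is what results when a C4=C5 alkene with a C6 allylic hydroxyl is epoxidised and opened at benzylic C5 with inversion. The remaining ring atoms C1, C2 and C3 can then be joined through the C2=C3 double bond without touching either centre.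

## Retrosynthetic reasoning

27 ⇒ 26. The two O–Si bonds are cut last. The bis-silyl ether 26 can pass through base, oxidant and ozonolysis steps that free phenols could not.

26 ⇒ 24 (through 25). In the oxirane the O–C6 bond is cut, not C4–O. C6 is a primary carbon without stereochemistry, whereas the C4–O bond carries the configuration. Forward, the primary hydroxyl of diol 24 is activated as tosylate 25 and displaced by the tertiary C4 oxygen. The oxirane is made late because it would otherwise be exposed to the carbanion used for ring closure.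

24 ⇒ 23 ⇒ 22. With the C4/C6 diol masked as the acetonide (23), the ring is cut at C2=C3. This is the only ring bond that holds no stereochemistry and joins two carbons at carbonyl oxidation level. A Horner–Wadsworth–Emmons closure of keto phosphonate 22 forms it in one direction only, and C2 arrives already carrying its methoxy group.

22 ⇒ 21. The C3 ketone is traced back to the 1,1-disubstituted alkene C3=CH2 of 21. A ketone at C3 cannot be present while C4=C5 is still an alkene (it would be a deactivated enone), and it would compete for the phosphonate anion.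

21 ⇒ 20 ⇒ 17 + 18. The C1–C2 bond is cut. Phosphonate 18 supplies C2 and its oxygen; its lithio derivative 19 adds to aldehyde 17 and adduct 20 is oxidised. This makes C1 a primary alcohol carbon of an open chain.

17 ⇒ 16 ⇒ 15 ⇒ 14. These are functional-group changes only. The aldehyde comes from the primary alcohol of 14. The pivalate on the C5 aryl ring is exchanged for a silyl ether through phenol 16, after the oxidation, so that the phenol is the only free hydroxyl when it is silylated.

14 ⇒ 13 ⇒ 12. The acetonide of 14 distinguishes C1–OH from C6–OH: in triol 13 only C6–OH has a hydroxyl on the neighbouring carbon (C4). The C5–OMe bond of 13 is then cut, giving epoxide 12. Forward, this is methanolysis at C5 with inversion while C4–O is kept. C5 is chosen because it is benzylic and is the distal carbon of the C6 epoxy alcohol.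

12 ⇒ 11. Both C–O bonds of the oxirane are cut together, giving the E-configured diene diol 11. Two stereocentres are reduced to one alkene geometry plus a chiral catalyst. The forward reaction must pick the tetrasubstituted C4=C5 alkene over the styrene, and one of its faces.

11 ⇒ 8 + 10. The C5–aryl bond is cut (Suzuki coupling of alkenyl iodide 8 with boronate 10). This lets the C5 ring carry its own electron-poor protecting group, and the coupling copies the alkene geometry.

8 ⇒ 3 + 4 (through 5, 6, 7). The C3–C4 and C5–I bonds are cut across the alkene. Alkyne 4 is symmetric, so there is no regiochemical question. Anti-addition of Grignard reagent 5 to dialkoxide 6 gives chelate 7, whose C–Mg bond is held cis to one CH2O group; this fixes the geometry needed in 11. The four carbons C6–C4–C5–C1 come from a commodity diol.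

3 ⇒ 2 ⇒ 1 and 10 ⇒ 9. These are standard interconversions from commercial phenols.

## Alternatives that were turned down

Alternative 1: The C3–C4 ring bond and the C5–OMe bond are cut, leading back to the flat, fully substituted 4-pyranone A1. Its ring oxygen links C3 and C4, and its C6 oxygen carries an O-methylmandelate, whichever enantiomer leads to the R configuration at C4 and C5. In the forward key step A1 is excited in the alcohol that is to be incorporated. The two carbons flanking the ring oxygen bond to each other, the bicyclic oxyallyl zwitterion is intercepted by solvent at the aryl-bearing terminus, and the resulting enolate opens the transient oxirane, leaving the former ring oxygen on C4 as the tertiary alcohol of A2.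
- For: one step makes the five-membered ring, both quaternary centres and their trans relation, since solvent must enter anti to the oxirane. On step economy and on relative configuration this route is stronger than the one chosen.
- Against: the absolute sense must come from an ester stereocentre four bonds from the nearest forming bond and free to rotate, so little facial bias can be expected. Capture must also choose the aryl-bearing over the methoxy-bearing terminus. Both silyloxyaryl groups and the product enone absorb light and invite secondary photochemistry.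
- Comparison: the chosen route is longer, but its absolute configuration comes from a catalyst bound directly to the reacting alkene through its allylic hydroxyls, and each centre is made in a thermal step of defined stereochemical course.

Alternative 2: C4–C5, C2=C3 and O–C6 are cut at once, giving the dimethoxy ketone A3 (C5, C1, C2) and the chloromethyl 1,2-dione A4 (C3, C4, C6). Under a chiral phase-transfer base the benzylic enolate of A3 would add through C5 to the central carbonyl of A4. The new C4 alkoxide would displace the halide on C6 (Darzens-type closure), and the C2 methylene would condense with the aryl ketone, giving A5, the bis-silyl ether of the target (identical with 26).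
- For: two short fragments, three bonds, two rings and both stereocentres in one flask, with no hydroxyl protecting groups. On step count it is clearly superior.
- Against: both stereocentres arise in the first, reversible aldol step between a fully substituted enolate carbon and a ketone, controlled only by an ion pair; no close analogy says the relative or absolute sense would be useful. A4 offers two carbonyl groups and an alkylating carbon to an ambident nucleophile, and A3 has a second enolisable site at C2, so several constitutions compete. A4 is also a very electrophilic, hydrate-prone compound.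
- Comparison: the chosen route separates these tasks. C4 and C5 come from a stereospecific addition to a geometrically defined alkene, and ring closure is left to a reaction that can go only one way.

Alternative 3: C1–C2 and C2–C3 are cut, removing C2 and leaving cyclobutanone A6 (C1, C3, C4, C5). A6 would come from a [2+2] cycloaddition in which a 1-arylethyl ether on the C4 oxygen is the chiral auxiliary. In the forward key step a silylated diazoalkane adds to the carbonyl of A6 under Lewis acid, and nitrogen is lost with migration of C3, inserting C2 to give cyclopentanone A7 with C4 and C5 untouched.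
- For: the auxiliary sits on a reacting carbon, and the suprafacial cycloaddition fixes the C4/C5 relation on a rigid ring. This is closer stereocontrol than a remote ester, and arguably a more predictable relative configuration than an epoxide opening at a tertiary benzylic carbon.
- Against: A7 is a saturated ketone without the C2 oxygen or the C2=C3 bond, so α-oxygenation, O-methylation and dehydrogenation must follow. The C3 stereocentre is made only to be destroyed. The auxiliary must be cleaved from a tertiary ether before the oxirane can be closed. Both cycloaddition partners are fully substituted at the reacting carbons, and the insertion must discriminate between migration of C3 and of the quaternary C5.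
- Comparison: the chosen route is of similar length but reaches the enol ether oxidation level directly, because C2 enters with its methoxy group, and it uses a catalytic source of chirality with no auxiliary to remove.

Key step: step 6

Assumption: the face rule of the tartrate-mediated epoxidation, established for allylic alcohols with one hydroxyl, is taken to hold for diol 11, whose two hydroxymethyl groups call for the same face.

Abbreviations: TIPSO = triisopropylsilyloxy; PivO = pivaloyloxy (2,2-dimethylpropanoyloxy); Ts = 4-toluenesulfonyl; PPTS = pyridinium 4-toluenesulfonate; DBU = 1,8-diazabicyclo[5.4.0]undec-7-ene; dppf = 1,1'-bis(diphenylphosphino)ferrocene. Locants C1–C6 are those defined in the analysis.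

Step 1
Reactants: 1 4'-hydroxyacetophenone
Product: 2 1-[4-(TIPSO)phenyl]ethan-1-one
Conditions: TIPSCl, imidazole, DMF, rt
Reagents that add atoms: chlorotriisopropylsilane, CC(C)[Si](Cl)(C(C)C)C(C)C
Why: Silylation of a phenol with a silyl chloride and imidazole. The bulky silyl ether tolerates the Grignard, cross-coupling and mild base steps ahead and is removed by fluoride at the end.

Step 2
Reactants: 2 1-[4-(TIPSO)phenyl]ethan-1-one
Product: 3 [4-(1-bromoethenyl)phenoxy]triisopropylsilane
Conditions: P(OPh)3, Br2, CH2Cl2, −60 °C; then Et3N, 2, −60 °C → reflux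
Reagents that add atoms: bromine, BrBr
Why: Conversion of an aryl methyl ketone into the 1-bromoalkene by a halophosphorane made in the flask: the enol oxygen is phosphorylated, bromide adds and Et3N eliminates. Only the terminal alkene can form.

Step 3
Reactants: 3 [4-(1-bromoethenyl)phenoxy]triisopropylsilane; 4 but-2-yne-1,4-diol
Product: 8 (2Z)-3-iodo-2-{1-[4-(TIPSO)phenyl]ethenyl}but-2-ene-1,4-diol, via Grignard reagent 5 (not isolated), via dialkoxide 6 (not isolated), via alkenylmagnesium chelate 7 (not isolated)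
Conditions: 3, Mg, THF, 40 °C; 4, MeMgCl (2 equiv), THF, 0 °C; combine, 65 °C; then I2, −78 → 0 °C
Reagents that add atoms: iodine, II
Why: Alkoxide-directed anti-carbomagnesiation of a propargylic alcohol: the alkenyl group adds to the alkyne carbon next to the coordinating alkoxide and magnesium ends on the other carbon inside a five-membered oxamagnesacycle, cis to that CH2O group; iodinolysis with retention fixes the Z geometry. The diol is used unprotected because a dialkoxide cannot be expelled from the alkenylmagnesium, whereas a propargylic ether would be lost by β-elimination to an allene.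

Step 4
Reactants: 9 4-(4,4,5,5-tetramethyl-1,3,2-dioxaborolan-2-yl)phenol
Product: 10 4-(4,4,5,5-tetramethyl-1,3,2-dioxaborolan-2-yl)phenyl pivalate
Conditions: PivCl, Et3N, DMAP (cat.), CH2Cl2, 0 °C → rt
Reagents that add atoms: pivaloyl chloride, CC(C)(C)C(Cl)=O
Why: Acylation of a phenol. The ring destined for C5 gets a pivalate because an acyloxy group is a much weaker donor than a silyloxy group, so the later tertiary benzylic epoxide does not ionise, and the hindered ester survives aqueous phosphate in the coupling.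

Step 5
Reactants: 8 (2Z)-3-iodo-2-{1-[4-(TIPSO)phenyl]ethenyl}but-2-ene-1,4-diol; 10 4-(4,4,5,5-tetramethyl-1,3,2-dioxaborolan-2-yl)phenyl pivalate
Product: 11 4-[(2E)-1,4-dihydroxy-3-{1-[4-(TIPSO)phenyl]ethenyl}but-2-en-2-yl]phenyl pivalate
Conditions: PdCl2(dppf) (5 mol %), K3PO4, 1,4-dioxane/H2O (10:1), 60 °C
Reagents that add atoms: none
Why: Suzuki–Miyaura coupling of an alkenyl iodide with an arylboronic ester goes with retention of alkene geometry, so the new aryl group stays cis to the hydroxymethyl group on C4 (E diene diol). Free allylic hydroxyls are tolerated and the iodide is the only reactive site.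

Step 6
Reactants: 11 4-[(2E)-1,4-dihydroxy-3-{1-[4-(TIPSO)phenyl]ethenyl}but-2-en-2-yl]phenyl pivalate
Product: 12 4-[(2R,3R)-2,3-bis(hydroxymethyl)-3-{1-[4-(TIPSO)phenyl]ethenyl}oxiran-2-yl]phenyl pivalate
Conditions: Ti(OiPr)4 (1.1 equiv), D-(−)-diisopropyl tartrate (1.3 equiv), tBuOOH (2.5 equiv), 4 Å molecular sieves, CH2Cl2, −25 °C
Reagents that add atoms: tert-butyl hydroperoxide, CC(C)(C)OO
Why: Either hydroxymethyl group of 11 exchanges onto titanium in the complex formed from Ti(OiPr)4 and the tartrate ester, and the tert-butyl peroxide bound to the same metal passes its distal oxygen to the C4=C5 π bond in one concerted step that makes both C–O bonds. The closest known reaction type is the Sharpless asymmetric epoxidation of tetrasubstituted (2,3,3-trisubstituted) allylic alcohols. The oxirane closes by this single suprafacial oxygen-atom transfer, a [2+1] addition with no open intermediate that could rotate, so the E geometry of 11 is copied into the ring: C6 stays cis to the C5 aryl group and the C3 branch cis to C1. The relative configuration of C4 and C5 is therefore set by the alkene geometry, and the absolute configuration by the ligand: D-(−)-diisopropyl tartrate attacks the face from which it turns (E)-3-substituted allylic alcohols into (2R,3R)-epoxy alcohols, which here corresponds to (2R,3R)-12. Because the two hydroxymethyl groups of the E-2-ene-1,4-diol are related by a local twofold axis, binding through either one presents the same alkene face, so the two modes reinforce each other. The step needs chemoselectivity for C4=C5 over the styrene, which is only homoallylic to C6–OH and cannot be held over the peroxide, and it needs the product to survive the Lewis acid: the pivaloyloxy group on the C5 ring withholds the donation that would let the tertiary benzylic C5–O bond ionise, and the work-up is kept non-acidic.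

Step 7
Reactants: 12 4-[(2R,3R)-2,3-bis(hydroxymethyl)-3-{1-[4-(TIPSO)phenyl]ethenyl}oxiran-2-yl]phenyl pivalate
Product: 13 4-[(2S,3R)-1,3,4-trihydroxy-2-methoxy-3-{1-[4-(TIPSO)phenyl]ethenyl}butan-2-yl]phenyl pivalate
Conditions: Ti(OiPr)4 (2 equiv), MeOH/CH2Cl2 (1:2), 0 → 35 °C
Reagents that add atoms: methanol, CO
Why: Titanium-assisted alcoholysis of a 2,3-epoxy alcohol: with C6–O and the oxirane oxygen held on titanium, methanol attacks the distal carbon C5, which is also the benzylic one, from the face opposite the C5–O bond, so C5 is inverted and C4–O is untouched. The acyloxy-substituted ring gives enough benzylic activation for attack at C5 but too little for a solvent-equilibrated cation, so the opening should remain stereospecific.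

Step 8
Reactants: 13 4-[(2S,3R)-1,3,4-trihydroxy-2-methoxy-3-{1-[4-(TIPSO)phenyl]ethenyl}butan-2-yl]phenyl pivalate
Product: 14 4-{(1S)-1-[(4R)-2,2-dimethyl-4-{1-[4-(TIPSO)phenyl]ethenyl}-1,3-dioxolan-4-yl]-2-hydroxy-1-methoxyethyl}phenyl pivalate
Conditions: Me2C(OMe)2, PPTS (cat.), acetone, rt
Reagents that add atoms: 2,2-dimethoxypropane, COC(C)(C)OC
Why: Acid-catalysed ketal exchange under thermodynamic control: the 1,2-diol (C6–OH, C4–OH) closes a dioxolane, whereas a six-membered ketal across C4–OH and C1–OH would force a substituent of the quaternary C4 into a syn-axial clash with a ketal methyl group. This leaves C1–OH as the only free hydroxyl; the weak acid does not protonate the electron-rich styrene.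

Step 9
Reactants: 14 4-{(1S)-1-[(4R)-2,2-dimethyl-4-{1-[4-(TIPSO)phenyl]ethenyl}-1,3-dioxolan-4-yl]-2-hydroxy-1-methoxyethyl}phenyl pivalate
Product: 15 4-{(1R)-1-[(4R)-2,2-dimethyl-4-{1-[4-(TIPSO)phenyl]ethenyl}-1,3-dioxolan-4-yl]-1-methoxy-2-oxoethyl}phenyl pivalate
Conditions: Dess–Martin periodinane, NaHCO3, CH2Cl2, 0 °C → rt
Reagents that add atoms: none
Why: Dess–Martin oxidation of a hindered primary alcohol to the aldehyde under buffered conditions. The aldehyde has no α-hydrogen, so C5 cannot epimerise (its descriptor changes only because of the new priority of C1).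

Step 10
Reactants: 15 4-{(1R)-1-[(4R)-2,2-dimethyl-4-{1-[4-(TIPSO)phenyl]ethenyl}-1,3-dioxolan-4-yl]-1-methoxy-2-oxoethyl}phenyl pivalate
Product: 16 (2R)-2-[(4R)-2,2-dimethyl-4-{1-[4-(TIPSO)phenyl]ethenyl}-1,3-dioxolan-4-yl]-2-(4-hydroxyphenyl)-2-methoxyacetaldehyde
Conditions: K2CO3, MeOH, 0 °C → rt
Reagents that add atoms: none
Why: Base-mediated methanolysis of an aryl ester, driven by the phenoxide leaving group. The acyl group has done its work once the epoxide is opened and has to go before the organolithium step; the aldehyde is not enolisable and the ketal is inert to carbonate.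

Step 11
Reactants: 16 (2R)-2-[(4R)-2,2-dimethyl-4-{1-[4-(TIPSO)phenyl]ethenyl}-1,3-dioxolan-4-yl]-2-(4-hydroxyphenyl)-2-methoxyacetaldehyde
Product: 17 (2R)-2-[(4R)-2,2-dimethyl-4-{1-[4-(TIPSO)phenyl]ethenyl}-1,3-dioxolan-4-yl]-2-methoxy-2-[4-(TIPSO)phenyl]acetaldehyde
Conditions: TIPSCl, imidazole, DMF, rt
Reagents that add atoms: chlorotriisopropylsilane, CC(C)[Si](Cl)(C(C)C)C(C)C
Why: Phenol silylation as in step 1 gives both rings the same fluoride-labile ether for the end game. Any silyl ether lost from the other ring in step 10 is restored here.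

Step 12
Reactants: 17 (2R)-2-[(4R)-2,2-dimethyl-4-{1-[4-(TIPSO)phenyl]ethenyl}-1,3-dioxolan-4-yl]-2-methoxy-2-[4-(TIPSO)phenyl]acetaldehyde; 18 dimethyl (methoxymethyl)phosphonate
Product: 20 dimethyl {(3S)-3-[(4R)-2,2-dimethyl-4-{1-[4-(TIPSO)phenyl]ethenyl}-1,3-dioxolan-4-yl]-2-hydroxy-1,3-dimethoxy-3-[4-(TIPSO)phenyl]propyl}phosphonate (epimer mixture at propyl C1/C2), via lithiated phosphonate 19 (not isolated)
Conditions: 18, n-BuLi, THF, −78 °C; then 17, −78 → −40 °C; AcOH, −78 °C
Reagents that add atoms: none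
Why: Addition of an α-lithiated phosphonate to an aldehyde; with lithium as counter-ion and a cold quench the β-hydroxyphosphonate is kept and does not eliminate. The two new stereocentres (C1, C2) form without control, which does not matter because both become sp2 carbons later.

Step 13
Reactants: 20 dimethyl {(3S)-3-[(4R)-2,2-dimethyl-4-{1-[4-(TIPSO)phenyl]ethenyl}-1,3-dioxolan-4-yl]-2-hydroxy-1,3-dimethoxy-3-[4-(TIPSO)phenyl]propyl}phosphonate
Product: 21 dimethyl {(3R)-3-[(4R)-2,2-dimethyl-4-{1-[4-(TIPSO)phenyl]ethenyl}-1,3-dioxolan-4-yl]-1,3-dimethoxy-2-oxo-3-[4-(TIPSO)phenyl]propyl}phosphonate (epimer mixture at propyl C1)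
Conditions: Dess–Martin periodinane, NaHCO3, CH2Cl2, rt
Reagents that add atoms: none
Why: Dess–Martin oxidation of the secondary alcohol gives the β-ketophosphonate. Addition and oxidation are preferred to acylating the phosphonate anion with an ester because C1 is a neopentyl position.

Step 14
Reactants: 21 dimethyl {(3R)-3-[(4R)-2,2-dimethyl-4-{1-[4-(TIPSO)phenyl]ethenyl}-1,3-dioxolan-4-yl]-1,3-dimethoxy-2-oxo-3-[4-(TIPSO)phenyl]propyl}phosphonate
Product: 22 dimethyl {(3R)-3-[(4R)-2,2-dimethyl-4-[4-(TIPSO)benzoyl]-1,3-dioxolan-4-yl]-1,3-dimethoxy-2-oxo-3-[4-(TIPSO)phenyl]propyl}phosphonate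
Conditions: O3, CH2Cl2/MeOH (4:1), −78 °C; then Me2S, −78 °C → rt
Reagents that add atoms: ozone, [O-][O+]=O
Why: Ozonolysis with reductive work-up cleaves the 1,1-disubstituted styrene, the only alkene in 21, to the C3 aryl ketone. Ozone is dosed to a dye end-point so that the silyloxy arenes are not attacked.

Step 15
Reactants: 22 dimethyl {(3R)-3-[(4R)-2,2-dimethyl-4-[4-(TIPSO)benzoyl]-1,3-dioxolan-4-yl]-1,3-dimethoxy-2-oxo-3-[4-(TIPSO)phenyl]propyl}phosphonate
Product: 23 (5R,6R)-6,8-dimethoxy-2,2-dimethyl-6,9-bis[4-(TIPSO)phenyl]-1,3-dioxaspiro[4.4]non-8-en-7-one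
Conditions: K2CO3, 18-crown-6, toluene, 70 °C
Reagents that add atoms: none
Why: Intramolecular Horner–Wadsworth–Emmons reaction: the phosphonate carbanion at C2 adds to the C3 ketone (five-membered ring closure) and dimethyl phosphate is lost, giving the C2=C3 enol ether double bond. C3 has no α-hydrogen and C4–O is tied up in the ketal, so neither enolisation nor retro-aldol cleavage competes, and C4 and C5 are not involved.

Step 16
Reactants: 23 (5R,6R)-6,8-dimethoxy-2,2-dimethyl-6,9-bis[4-(TIPSO)phenyl]-1,3-dioxaspiro[4.4]non-8-en-7-one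
Product: 24 (4R,5R)-4-hydroxy-4-(hydroxymethyl)-2,5-dimethoxy-3,5-bis[4-(TIPSO)phenyl]cyclopent-2-en-1-one
Conditions: AcOH/H2O/THF (3:1:1), 45 °C
Reagents that add atoms: none
Why: Mild aqueous acid hydrolysis of the isopropylidene ketal. Aryl silyl ethers and the 2-methoxy enone (an enol ether deactivated by the carbonyl group) tolerate these conditions.

Step 17
Reactants: 24 (4R,5R)-4-hydroxy-4-(hydroxymethyl)-2,5-dimethoxy-3,5-bis[4-(TIPSO)phenyl]cyclopent-2-en-1-one
Product: 26 (3R,4R)-4,6-dimethoxy-4,7-bis[4-(TIPSO)phenyl]-1-oxaspiro[2.4]hept-6-en-5-one, via primary tosylate 25 (not isolated)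
Conditions: TsCl, Et3N, DMAP (cat.), CH2Cl2, 0 °C → rt; then DBU, 0 °C → rt
Reagents that add atoms: none
Why: Selective sulfonylation of the primary hydroxyl, then 3-exo-tet displacement by the tertiary C4 oxygen, closes the oxirane; the C4–O bond is not broken, so the configuration from step 6 is kept. A weak amidine base keeps the alkoxide concentration low, and closure onto the adjacent sulfonate should outrun retro-aldol cleavage of C4–C5.

Step 18
Reactants: 26 (3R,4R)-4,6-dimethoxy-4,7-bis[4-(TIPSO)phenyl]-1-oxaspiro[2.4]hept-6-en-5-one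
Product: 27 (3R,4R)-4,7-bis(4-hydroxyphenyl)-4,6-dimethoxy-1-oxaspiro[2.4]hept-6-en-5-one
Conditions: Bu4NF, AcOH (1:1), THF, 0 °C
Reagents that add atoms: none
Why: Fluoride cleavage of the two aryl silyl ethers. Buffering with acetic acid avoids free phenoxide, which could open the oxirane or ionise the benzylic ether at C5.

Compound list

1 | 4'-hydroxyacetophenone | CC(=O)c1ccc(O)cc1 | starting material
2 | 1-[4-(triisopropylsilyloxy)phenyl]ethan-1-one | CC(=O)c1ccc(O[Si](C(C)C)(C(C)C)C(C)C)cc1 | intermediate
3 | [4-(1-bromoethenyl)phenoxy]triisopropylsilane | C=C(Br)c1ccc(O[Si](C(C)C)(C(C)C)C(C)C)cc1 | intermediate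
4 | but-2-yne-1,4-diol | OCC#CCO | starting material
5 | {1-[4-(triisopropylsilyloxy)phenyl]ethenyl}magnesium bromide (not isolated) | C=C([Mg]Br)c1ccc(O[Si](C(C)C)(C(C)C)C(C)C)cc1 | intermediate
6 | bis(chloromagnesium) but-2-yne-1,4-diolate (not isolated) | Cl[Mg]OCC#CCO[Mg]Cl | intermediate
7 | 3-[(chloromagnesiooxy)methyl]-4-{1-[4-(triisopropylsilyloxy)phenyl]ethenyl}-2,5-dihydro-1,2-oxamagnesole (not isolated) | C=C(c1ccc(O[Si](C(C)C)(C(C)C)C(C)C)cc1)C1=C(CO[Mg]Cl)[Mg]OC1 | intermediate
8 | (2Z)-3-iodo-2-{1-[4-(triisopropylsilyloxy)phenyl]ethenyl}but-2-ene-1,4-diol | OC/C(C(=C)c1ccc(O[Si](C(C)C)(C(C)C)C(C)C)cc1)=C(\I)CO | intermediate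
9 | 4-(4,4,5,5-tetramethyl-1,3,2-dioxaborolan-2-yl)phenol | CC1(C)OB(OC1(C)C)c1ccc(O)cc1 | starting material
10 | 4-(4,4,5,5-tetramethyl-1,3,2-dioxaborolan-2-yl)phenyl 2,2-dimethylpropanoate | CC1(C)OB(OC1(C)C)c1ccc(OC(=O)C(C)(C)C)cc1 | intermediate
11 | 4-[(2E)-1,4-dihydroxy-3-{1-[4-(triisopropylsilyloxy)phenyl]ethenyl}but-2-en-2-yl]phenyl 2,2-dimethylpropanoate | OC/C(C(=C)c1ccc(O[Si](C(C)C)(C(C)C)C(C)C)cc1)=C(\c1ccc(OC(=O)C(C)(C)C)cc1)CO | intermediate
12 | 4-[(2R,3R)-2,3-bis(hydroxymethyl)-3-{1-[4-(triisopropylsilyloxy)phenyl]ethenyl}oxiran-2-yl]phenyl 2,2-dimethylpropanoate | OC[C@@]1(C(=C)c2ccc(O[Si](C(C)C)(C(C)C)C(C)C)cc2)O[C@]1(c2ccc(OC(=O)C(C)(C)C)cc2)CO | intermediate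
13 | 4-[(2S,3R)-1,3,4-trihydroxy-2-methoxy-3-{1-[4-(triisopropylsilyloxy)phenyl]ethenyl}butan-2-yl]phenyl 2,2-dimethylpropanoate | OC[C@](O)(C(=C)c1ccc(O[Si](C(C)C)(C(C)C)C(C)C)cc1)[C@](OC)(c1ccc(OC(=O)C(C)(C)C)cc1)CO | intermediate
14 | 4-{(1S)-1-[(4R)-2,2-dimethyl-4-{1-[4-(triisopropylsilyloxy)phenyl]ethenyl}-1,3-dioxolan-4-yl]-2-hydroxy-1-methoxyethyl}phenyl 2,2-dimethylpropanoate | CC1(C)OC[C@](O1)(C(=C)c1ccc(O[Si](C(C)C)(C(C)C)C(C)C)cc1)[C@](OC)(c1ccc(OC(=O)C(C)(C)C)cc1)CO | intermediate
15 | 4-{(1R)-1-[(4R)-2,2-dimethyl-4-{1-[4-(triisopropylsilyloxy)phenyl]ethenyl}-1,3-dioxolan-4-yl]-1-methoxy-2-oxoethyl}phenyl 2,2-dimethylpropanoate | CC1(C)OC[C@](O1)(C(=C)c1ccc(O[Si](C(C)C)(C(C)C)C(C)C)cc1)[C@](OC)(c1ccc(OC(=O)C(C)(C)C)cc1)C=O | intermediate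
16 | (2R)-2-[(4R)-2,2-dimethyl-4-{1-[4-(triisopropylsilyloxy)phenyl]ethenyl}-1,3-dioxolan-4-yl]-2-(4-hydroxyphenyl)-2-methoxyacetaldehyde | CC1(C)OC[C@](O1)(C(=C)c1ccc(O[Si](C(C)C)(C(C)C)C(C)C)cc1)[C@](OC)(c1ccc(O)cc1)C=O | intermediate
17 | (2R)-2-[(4R)-2,2-dimethyl-4-{1-[4-(triisopropylsilyloxy)phenyl]ethenyl}-1,3-dioxolan-4-yl]-2-methoxy-2-[4-(triisopropylsilyloxy)phenyl]acetaldehyde | CC1(C)OC[C@](O1)(C(=C)c1ccc(O[Si](C(C)C)(C(C)C)C(C)C)cc1)[C@](OC)(c1ccc(O[Si](C(C)C)(C(C)C)C(C)C)cc1)C=O | intermediate
18 | dimethyl (methoxymethyl)phosphonate | COCP(=O)(OC)OC | starting material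
19 | dimethyl [lithio(methoxy)methyl]phosphonate (not isolated) | [Li]C(OC)P(=O)(OC)OC | intermediate
20 | dimethyl {(3S)-3-[(4R)-2,2-dimethyl-4-{1-[4-(triisopropylsilyloxy)phenyl]ethenyl}-1,3-dioxolan-4-yl]-2-hydroxy-1,3-dimethoxy-3-[4-(triisopropylsilyloxy)phenyl]propyl}phosphonate, epimers at C1 and C2 of the propyl chain | CC1(C)OC[C@](O1)(C(=C)c1ccc(O[Si](C(C)C)(C(C)C)C(C)C)cc1)[C@](OC)(c1ccc(O[Si](C(C)C)(C(C)C)C(C)C)cc1)C(O)C(OC)P(=O)(OC)OC | intermediate
21 | dimethyl {(3R)-3-[(4R)-2,2-dimethyl-4-{1-[4-(triisopropylsilyloxy)phenyl]ethenyl}-1,3-dioxolan-4-yl]-1,3-dimethoxy-2-oxo-3-[4-(triisopropylsilyloxy)phenyl]propyl}phosphonate, epimers at C1 of the propyl chain | CC1(C)OC[C@](O1)(C(=C)c1ccc(O[Si](C(C)C)(C(C)C)C(C)C)cc1)[C@](OC)(c1ccc(O[Si](C(C)C)(C(C)C)C(C)C)cc1)C(=O)C(OC)P(=O)(OC)OC | intermediate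
22 | dimethyl {(3R)-3-[(4R)-2,2-dimethyl-4-[4-(triisopropylsilyloxy)benzoyl]-1,3-dioxolan-4-yl]-1,3-dimethoxy-2-oxo-3-[4-(triisopropylsilyloxy)phenyl]propyl}phosphonate, epimers at C1 of the propyl chain | CC1(C)OC[C@](O1)(C(=O)c1ccc(O[Si](C(C)C)(C(C)C)C(C)C)cc1)[C@](OC)(c1ccc(O[Si](C(C)C)(C(C)C)C(C)C)cc1)C(=O)C(OC)P(=O)(OC)OC | intermediate
23 | (5R,6R)-6,8-dimethoxy-2,2-dimethyl-6,9-bis[4-(triisopropylsilyloxy)phenyl]-1,3-dioxaspiro[4.4]non-8-en-7-one | COC1=C(c3ccc(O[Si](C(C)C)(C(C)C)C(C)C)cc3)[C@@]2(COC(C)(C)O2)[C@](OC)(c3ccc(O[Si](C(C)C)(C(C)C)C(C)C)cc3)C1=O | intermediate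
24 | (4R,5R)-4-hydroxy-4-(hydroxymethyl)-2,5-dimethoxy-3,5-bis[4-(triisopropylsilyloxy)phenyl]cyclopent-2-en-1-one | COC1=C(c2ccc(O[Si](C(C)C)(C(C)C)C(C)C)cc2)[C@@](O)(CO)[C@](OC)(c2ccc(O[Si](C(C)C)(C(C)C)C(C)C)cc2)C1=O | intermediate
25 | {(1R,5R)-1-hydroxy-3,5-dimethoxy-4-oxo-2,5-bis[4-(triisopropylsilyloxy)phenyl]cyclopent-2-en-1-yl}methyl 4-methylbenzenesulfonate (not isolated) | COC1=C(c2ccc(O[Si](C(C)C)(C(C)C)C(C)C)cc2)[C@@](O)(COS(=O)(=O)c2ccc(C)cc2)[C@](OC)(c2ccc(O[Si](C(C)C)(C(C)C)C(C)C)cc2)C1=O | intermediate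
26 | (3R,4R)-4,6-dimethoxy-4,7-bis[4-(triisopropylsilyloxy)phenyl]-1-oxaspiro[2.4]hept-6-en-5-one | COC1=C(c2ccc(O[Si](C(C)C)(C(C)C)C(C)C)cc2)[C@@]2(CO2)[C@](OC)(c2ccc(O[Si](C(C)C)(C(C)C)C(C)C)cc2)C1=O | intermediate
27 | (3R,4R)-4,7-bis(4-hydroxyphenyl)-4,6-dimethoxy-1-oxaspiro[2.4]hept-6-en-5-one (CNP0504072.1) | COC1=C(c2ccc(O)cc2)[C@@]2(CO2)[C@](OC)(c2ccc(O)cc2)C1=O | target

Total step count: 18. Longest linear sequence: 17 steps (steps 1–3 and 5–18, from 1 to 27); step 4 is the only step off the main line.

Least certain steps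

Step 6 (key step). Oxygen transfer may reach the wrong alkene face, or turnover may be slow. The aryl group cis to whichever hydroxymethyl binds points into the ligand sphere, and the diol can bridge two metal centres; a slow reaction also gives the Lewis acid time to open the product. Fallback, from 11: epoxidise without a chiral ligand (VO(acac)2, tBuOOH, CH2Cl2, 0 °C; hydroxyl-directed and still a stereospecific syn transfer) to the racemic epoxy diol F1. Carry this through the conditions of steps 7 and 8 to the racemic triol F2 and the racemic acetonide alcohol F3. Resolve F3 by lipase-catalysed acetylation of its primary hydroxyl (vinyl acetate, lipase from Burkholderia cepacia). The enzyme leaves one antipode untouched; 14 is collected either directly or, if it is the acylated antipode, by enzymatic hydrolysis of its acetate F4. The route is rejoined at 14.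

Step 3. Addition of the hindered 1-arylvinyl Grignard reagent to the poorly soluble dialkoxide may be too slow, so that the reagent is consumed by homocoupling and protonation. Fallback, from 4 and 3, with the alkene built by cross-coupling instead of carbometalation: anti-addition of bromine to 4 gives (E)-2,3-dibromobut-2-ene-1,4-diol F5. Bromide 3 is converted (B2pin2, KOAc, PdCl2(dppf), dioxane, 80 °C) into the 1-arylvinyl pinacol boronate F6. Suzuki coupling of F5 with one equivalent of 10 gives the monobromide F7, in which the aryl group is already cis to the hydroxymethyl on the neighbouring carbon. A second coupling, with F6, gives 11 with retention.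

Step 7. Configuration at C5 may leak if ionisation runs ahead of methanol attack at this tertiary benzylic centre; a second titanium chelate through C1–OH may also divert attack to C4. Fallback, from 9 and 8, with the C5 ring carrying a sulfonate, which is a net acceptor and cannot be transesterified. Boronate 9 is converted into its methanesulfonate F8 (MsCl, Et3N) and coupled with 8 as in step 5 to the dienediol mesylate F9. Epoxidation as in step 6 gives the epoxy diol mesylate F10, and titanium-assisted methanolysis (now at 40–50 °C) gives the triol mesylate F11. The sulfonate is removed with LiN(iPr)2 in THF at −78 → 0 °C (E1cB loss of sulfene) to the phenol triol F12. Only its phenoxide is acylated by pivaloyl chloride under Schotten–Baumann conditions (aqueous NaOH/CH2Cl2), which gives 13.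

Step 15. The stabilised, α-methoxylated phosphonate carbanion may fail to add to the hindered, electron-rich aryl ketone, leaving 22 to decompose by dephosphonylation. Fallback, from 17, with an aldol condensation in place of the olefination. Methoxymethyllithium (Bu3SnCH2OMe, n-BuLi, THF, −78 °C) adds to 17 to give the carbinol F13. Dess–Martin oxidation gives the methoxymethyl ketone F14, and ozonolysis as in step 14 the 1,4-diketone F15. KOtBu in THF then adds the only possible enolate (C2) to the C3 ketone, and the aldol F16 loses water (E1cB, on warming or after mesylation) to give 23.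

Further compounds

F1 | step 6 | racemic 4-[2,3-bis(hydroxymethyl)-3-{1-[4-(triisopropylsilyloxy)phenyl]ethenyl}oxiran-2-yl]phenyl 2,2-dimethylpropanoate, (2R,3R) and (2S,3S) | OC[C@@]1(C(=C)c2ccc(O[Si](C(C)C)(C(C)C)C(C)C)cc2)O[C@]1(c2ccc(OC(=O)C(C)(C)C)cc2)CO.OC[C@]1(C(=C)c2ccc(O[Si](C(C)C)(C(C)C)C(C)C)cc2)O[C@@]1(c2ccc(OC(=O)C(C)(C)C)cc2)CO
F2 | step 6 | racemic 4-[1,3,4-trihydroxy-2-methoxy-3-{1-[4-(triisopropylsilyloxy)phenyl]ethenyl}butan-2-yl]phenyl 2,2-dimethylpropanoate, (2S,3R) and (2R,3S) | OC[C@](O)(C(=C)c1ccc(O[Si](C(C)C)(C(C)C)C(C)C)cc1)[C@](OC)(c1ccc(OC(=O)C(C)(C)C)cc1)CO.OC[C@@](O)(C(=C)c1ccc(O[Si](C(C)C)(C(C)C)C(C)C)cc1)[C@@](OC)(c1ccc(OC(=O)C(C)(C)C)cc1)CO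
F3 | step 6 | racemic 14, both enantiomers of the acetonide alcohol | CC1(C)OC[C@](O1)(C(=C)c1ccc(O[Si](C(C)C)(C(C)C)C(C)C)cc1)[C@](OC)(c1ccc(OC(=O)C(C)(C)C)cc1)CO.CC1(C)OC[C@@](O1)(C(=C)c1ccc(O[Si](C(C)C)(C(C)C)C(C)C)cc1)[C@@](OC)(c1ccc(OC(=O)C(C)(C)C)cc1)CO
F4 | step 6 | acetate of 14: 4-{(1S)-2-acetoxy-1-[(4R)-2,2-dimethyl-4-{1-[4-(triisopropylsilyloxy)phenyl]ethenyl}-1,3-dioxolan-4-yl]-1-methoxyethyl}phenyl 2,2-dimethylpropanoate | CC1(C)OC[C@](O1)(C(=C)c1ccc(O[Si](C(C)C)(C(C)C)C(C)C)cc1)[C@](OC)(c1ccc(OC(=O)C(C)(C)C)cc1)COC(C)=O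
F5 | step 3 | (2E)-2,3-dibromobut-2-ene-1,4-diol | OC/C(Br)=C(\Br)CO
F6 | step 3 | triisopropyl{4-[1-(4,4,5,5-tetramethyl-1,3,2-dioxaborolan-2-yl)ethenyl]phenoxy}silane | C=C(B1OC(C)(C)C(C)(C)O1)c1ccc(O[Si](C(C)C)(C(C)C)C(C)C)cc1
F7 | step 3 | 4-[(2Z)-3-bromo-1,4-dihydroxybut-2-en-2-yl]phenyl 2,2-dimethylpropanoate | OC/C(Br)=C(\c1ccc(OC(=O)C(C)(C)C)cc1)CO
F8 | step 7 | 4-(4,4,5,5-tetramethyl-1,3,2-dioxaborolan-2-yl)phenyl methanesulfonate | CC1(C)OB(OC1(C)C)c1ccc(OS(C)(=O)=O)cc1
F9 | step 7 | 4-[(2E)-1,4-dihydroxy-3-{1-[4-(triisopropylsilyloxy)phenyl]ethenyl}but-2-en-2-yl]phenyl methanesulfonate | OC/C(C(=C)c1ccc(O[Si](C(C)C)(C(C)C)C(C)C)cc1)=C(\c1ccc(OS(C)(=O)=O)cc1)CO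
F10 | step 7 | 4-[(2R,3R)-2,3-bis(hydroxymethyl)-3-{1-[4-(triisopropylsilyloxy)phenyl]ethenyl}oxiran-2-yl]phenyl methanesulfonate | OC[C@@]1(C(=C)c2ccc(O[Si](C(C)C)(C(C)C)C(C)C)cc2)O[C@]1(c2ccc(OS(C)(=O)=O)cc2)CO
F11 | step 7 | 4-[(2S,3R)-1,3,4-trihydroxy-2-methoxy-3-{1-[4-(triisopropylsilyloxy)phenyl]ethenyl}butan-2-yl]phenyl methanesulfonate | OC[C@](O)(C(=C)c1ccc(O[Si](C(C)C)(C(C)C)C(C)C)cc1)[C@](OC)(c1ccc(OS(C)(=O)=O)cc1)CO
F12 | step 7 | (2R,3S)-3-(4-hydroxyphenyl)-3-methoxy-2-{1-[4-(triisopropylsilyloxy)phenyl]ethenyl}butane-1,2,4-triol | OC[C@](O)(C(=C)c1ccc(O[Si](C(C)C)(C(C)C)C(C)C)cc1)[C@](OC)(c1ccc(O)cc1)CO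
F13 | step 15 | (3S)-3-[(4R)-2,2-dimethyl-4-{1-[4-(triisopropylsilyloxy)phenyl]ethenyl}-1,3-dioxolan-4-yl]-1,3-dimethoxy-3-[4-(triisopropylsilyloxy)phenyl]propan-2-ol, both C2 epimers | CC1(C)OC[C@](O1)(C(=C)c1ccc(O[Si](C(C)C)(C(C)C)C(C)C)cc1)[C@](OC)(c1ccc(O[Si](C(C)C)(C(C)C)C(C)C)cc1)C(O)COC
F14 | step 15 | (1R)-1-[(4R)-2,2-dimethyl-4-{1-[4-(triisopropylsilyloxy)phenyl]ethenyl}-1,3-dioxolan-4-yl]-1,3-dimethoxy-1-[4-(triisopropylsilyloxy)phenyl]propan-2-one | CC1(C)OC[C@](O1)(C(=C)c1ccc(O[Si](C(C)C)(C(C)C)C(C)C)cc1)[C@](OC)(c1ccc(O[Si](C(C)C)(C(C)C)C(C)C)cc1)C(=O)COC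
F15 | step 15 | (1R)-1-[(4R)-2,2-dimethyl-4-[4-(triisopropylsilyloxy)benzoyl]-1,3-dioxolan-4-yl]-1,3-dimethoxy-1-[4-(triisopropylsilyloxy)phenyl]propan-2-one | CC1(C)OC[C@](O1)(C(=O)c1ccc(O[Si](C(C)C)(C(C)C)C(C)C)cc1)[C@](OC)(c1ccc(O[Si](C(C)C)(C(C)C)C(C)C)cc1)C(=O)COC
F16 | step 15 | (5S,6R)-9-hydroxy-6,8-dimethoxy-2,2-dimethyl-6,9-bis[4-(triisopropylsilyloxy)phenyl]-1,3-dioxaspiro[4.4]nonan-7-one, epimers at C8 and C9 | COC1C(O)(c3ccc(O[Si](C(C)C)(C(C)C)C(C)C)cc3)[C@@]2(COC(C)(C)O2)[C@](OC)(c3ccc(O[Si](C(C)C)(C(C)C)C(C)C)cc3)C1=O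
A1 | alternative 1 | {5-methoxy-4-oxo-3,6-bis[4-(triisopropylsilyloxy)phenyl]-4H-pyran-2-yl}methyl 2-methoxy-2-phenylacetate, one enantiomer (mandelate stereocentre left unspecified in the SMILES of A1 and A2) | COC1=C(c2ccc(O[Si](C(C)C)(C(C)C)C(C)C)cc2)OC(COC(=O)C(OC)c2ccccc2)=C(c2ccc(O[Si](C(C)C)(C(C)C)C(C)C)cc2)C1=O
A2 | alternative 1 | {(1R,5R)-1-hydroxy-3,5-dimethoxy-4-oxo-2,5-bis[4-(triisopropylsilyloxy)phenyl]cyclopent-2-en-1-yl}methyl 2-methoxy-2-phenylacetate | COC1=C(c2ccc(O[Si](C(C)C)(C(C)C)C(C)C)cc2)[C@@](O)(COC(=O)C(OC)c2ccccc2)[C@](OC)(c2ccc(O[Si](C(C)C)(C(C)C)C(C)C)cc2)C1=O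
A3 | alternative 2 | 1,3-dimethoxy-1-[4-(triisopropylsilyloxy)phenyl]propan-2-one | COCC(=O)C(OC)c1ccc(O[Si](C(C)C)(C(C)C)C(C)C)cc1
A4 | alternative 2 | 3-chloro-1-[4-(triisopropylsilyloxy)phenyl]propane-1,2-dione | O=C(CCl)C(=O)c1ccc(O[Si](C(C)C)(C(C)C)C(C)C)cc1
A5 | alternative 2 | (3R,4R)-4,6-dimethoxy-4,7-bis[4-(triisopropylsilyloxy)phenyl]-1-oxaspiro[2.4]hept-6-en-5-one, identical with 26 | COC1=C(c2ccc(O[Si](C(C)C)(C(C)C)C(C)C)cc2)[C@@]2(CO2)[C@](OC)(c2ccc(O[Si](C(C)C)(C(C)C)C(C)C)cc2)C1=O
A6 | alternative 3 | 3-(tert-butyldimethylsilyloxymethyl)-2-methoxy-2,4-bis[4-(triisopropylsilyloxy)phenyl]-3-[1-(2,4,6-triisopropylphenyl)ethoxy]cyclobutan-1-one, configured as in A7 | O=C1[C@H](c2ccc(O[Si](C(C)C)(C(C)C)C(C)C)cc2)[C@@](O[C@@H](C)c2c(C(C)C)cc(C(C)C)cc2C(C)C)(CO[Si](C)(C)C(C)(C)C)[C@]1(OC)c2ccc(O[Si](C(C)C)(C(C)C)C(C)C)cc2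
A7 | alternative 3 | 3-(tert-butyldimethylsilyloxymethyl)-2-methoxy-2,4-bis[4-(triisopropylsilyloxy)phenyl]-3-[1-(2,4,6-triisopropylphenyl)ethoxy]cyclopentan-1-one, configuration as in the SMILES | C1[C@H](c2ccc(O[Si](C(C)C)(C(C)C)C(C)C)cc2)[C@@](O[C@@H](C)c2c(C(C)C)cc(C(C)C)cc2C(C)C)(CO[Si](C)(C)C(C)(C)C)[C@](OC)(c2ccc(O[Si](C(C)C)(C(C)C)C(C)C)cc2)C1=O
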